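## Analysis of the target

Compound 26 is a C20 diterpenoid diacetate on a perhydroazulene. A cyclopentane (C1, C2, C3, C3a, C8a; azulene numbering) is fused to a cycloheptane (C3a, C4 to C8, C8a). C3a carries a methyl group, C5 an acetoxy group, C6 an exocyclic methylene, and C1 the chain C1'(OH)(CH3)–C2'H2–C3'H2–C4'H(OAc)–C(CH3)=CH2.

There are six stereocentres: C1 (S), C3a (R), C5 (S), C8a (S), C1' (S) and C4' (S). The ring fusion is trans (C3a–CH3 anti to C8a–H). The C1 chain lies on the face of the C3a methyl and of the C8 ring bond, so C1–H and C8a–H are cis and the chain sits in the more crowded, pseudo-axial position that only a kinetically controlled step delivers. The C5 acetate is trans to the angular methyl, that is equatorial on the seven-membered ring. C1' is contiguous with C1 and can borrow its bias; C4' is insulated from all other stereocentres by two methylene groups and needs its own source of chirality.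

Sensitive functions are the two allylic acetates (ionisation, allylic transposition, hydrolysis), the tertiary alcohol (dehydration) and two 1,1-disubstituted alkenes, which rule out hydrogenation or hydroboration once they are present. The hard parts are the quaternary centre next to a tertiary centre with the trans arrangement, the seven-membered ring with its 2-methylene-1-ol motif, and three stereocentres (C1, C1', C5) that must be set on mobile intermediates.

The strategy rests on the cyclopentane. C3a carries a methyl and the C4 arm, C8a carries hydrogen and the C8 arm trans to C4, and C1 next to C8a carries the only other substituent. This is the imprint of a conjugate methyl addition to a 3-substituted cyclopent-2-enone (carbonyl carbon = C1) whose enolate is alkylated at C8a.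

## Retrosynthetic reasoning

26 is traced to triol 25 by removing the two acetyl groups. Both secondary hydroxyls are allylic and unhindered and the third is tertiary, so one acetylation at the very end differentiates them and keeps the labile allylic esters out of all earlier steps.

In 25 the C5–C6 bond is cut, giving aldehyde 24 with a 2-bromoalkene at C6. This is the one ring bond whose formation creates the allylic alcohol and keeps the methylene in a single step. The forward reaction is an alkenylchromium addition that must close a seven-membered ring and place the C5 oxygen equatorial, trans to the C3a methyl. Cutting here also means the exocyclic methylene never has to survive the hydroboration used earlier.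

24 is 23 with the aldehyde masked as a dioxolane and C4'–O as a silyl ether. 23 is cut at C1'–C2' into methyl ketone 17 and the side-chain bromide 21, used as its Grignard reagent 22. The cut is placed so that the chain, not the methyl, is the incoming nucleophile; Felkin–Anh addition next to C1 then gives (S)-C1'. C4', which nothing in the ring can control, is made separately: 21 comes from allylic alcohol 20, that from epoxide 19 by isomerisation, and 19 from the achiral bromoalkene 18 by catalytic asymmetric epoxidation.

17 is simplified by functional-group changes only. The ketone comes from secondary alcohol 16, the 2-bromoalkene of 16 from terminal alkyne 14 by Markovnikov hydrometalation and bromination, 14 from aldehyde 13 by one-carbon homologation, and 13 from diol 12 by oxidation of the primary hydroxyl alone. These steps turn a three-carbon arm ending in CH2OH into C8–C7–C6(Br)=CH2 without a protecting group.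

Diol 12 is cut back to diene 10 by removing both hydroxyls and the C1–H. One hydroboration serves the allyl terminus (C6) and the ethylidene (C1/C1'), and C1 is set here by addition anti to the C3a methyl and the C8 arm. 10 comes from ketone 9 by Wittig ethylidenation, which adds C1' and its methyl.

Ketone 9 is cut at C3a–CH3 and at C8a–C8, giving enone 4, trimethylaluminium 5 and allyl iodide 6. These are the two bonds to the stereocentres of the cyclopentane, they form at the β- and α-carbons of one enone in one operation, and the three pieces are trivial. The forward reaction has to choose the enantioface at C3a and then the enolate face anti to the acetal arm. The carbonyl that drives both events remains as the C1 handle, and the two arms already hold C4/C5 and C8/C7/C6.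

Enone 4 is cut at C3a–C4 into 3-ethoxycyclopentenone 1 and Grignard reagent 2; addition to the vinylogous ester and acid work-up transposes the carbonyl.

## Alternatives that were turned down

Alternative 1: Both rings are disconnected at once through the bonds C8a–C3a and C6–C7. In the forward sense a chiral dirhodium tetracarboxylate decomposes the vinyl diazoketone A1. The carbenoid at C8a cyclopropanates the tethered C3a=C4 alkene to the cis-divinylcyclopropane A2, which undergoes Cope rearrangement (C8a–C4 breaks, C6–C7 forms) to the hydroazulenone A3.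
- For: two rings and the quaternary centre C3a arise in one catalytic step, the C1 carbonyl is in place, and C5 already carries oxygen as a silyl enol ether. In ring-forming economy this is clearly stronger than the chosen route, which spends steps 5 to 7 and 14 on the seven-membered ring.
- Against: A3 leaves C8a trigonal, so the trans fusion must be made afterwards by reducing the C8=C8a enone, and neither hydride delivery nor enolate protonation at a hydroazulene fusion carbon is reliably trans-selective. The C5 oxygen arrives as a ketone, whose reduction from the face away from the axial methyl would give the axial, wrong alcohol. The C6 methylene is still missing. Enantiocontrol in intramolecular cyclopropanation by a vinyl diazoketone is less dependable than with donor/acceptor diazo esters, and A1 needs a geometrically pure (E)-siloxydiene.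
- Comparison: the chosen strategy gives both cyclopentane stereocentres as saturated carbons, with the trans relation fixed, after two steps.

Alternative 2: C5–C6 is disconnected with the whole side chain, including the C4' acetate, in place. CrCl2 with catalytic NiCl2 converts the alkenyl bromide of A4 into an alkenylchromium species that adds to the C5 aldehyde and gives A5, one acetylation short of 26.
- For: the reaction is mild and aldehyde-selective, tolerates the acetate and the free tertiary hydroxyl, makes the allylic alcohol while keeping the methylene, and is the most convergent possible ending. On the bond itself this alternative is as strong as the chosen plan, which closes the ring the same way (24 to 25).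
- Against: as the organising idea it presupposes the substituted cyclopentane (quaternary C3a, C4 and C8 trans, the C1 chain cis to C8) and does not say how it is made, so the real difficulty moves into the synthesis of A4. It also needs one acetylation of C4' before the closure and another of C5 after it.
- Comparison: the chosen strategy supplies what A4 needs, through 9, and by closing the ring with C4'–OH free it finishes both esters in one step.

Alternative 3: C1–C2 is disconnected by ring contraction, the cyclopentane deriving from a cyclohexanone in a six–seven bicycle assembled by Robinson annulation. Photolysis of the α-diazoketone A6 in methanol triggers a Wolff rearrangement (C2 migrates to C1), and the ketene is trapped as the C1 methyl ester A7.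
- For: the annulation is a well-tried route to the angular methyl. The trans fusion can be fixed by dissolving-metal reduction more securely than by the enolate allylation of the chosen route. The seven-membered ring is present from the start, so no medium-ring closure is needed. Protonation of the ketene-derived enol from the face away from the angular methyl gives the required C1 configuration.
- Against: the sequence to A6 (annulation, enantiocontrol of a cyclisation onto a seven-membered diketone, reduction, ketalisation, diazo transfer) is long for what it delivers. A7 carries an epimerisable ester in its less stable orientation through the following basic steps. The C5 ketone must then be methylenated at C6 and reduced, and hydride attack from the face away from the axial methyl gives the axial C5 alcohol, the opposite of what is needed.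
- Comparison: the chosen route reaches a comparable stage (9) in two steps and introduces C5–O and the C6 methylene together, under conformational control that favours the equatorial alcohol.

Key step: step 2

Assumption: for the two catalyst-controlled steps (2 and 9) the antipode of the chiral catalyst is defined by the product configuration it must deliver; the stated antipode follows the usual transition-state model and is exchanged for its mirror image if the sense proves opposite.

## Route

Step 1
Reactants: 1 3-ethoxycyclopent-2-en-1-one; 2 (1,3-dioxolan-2-ylmethyl)magnesium bromide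
Product: 4 3-(1,3-dioxolan-2-ylmethyl)cyclopent-2-en-1-one, via bromomagnesium alkoxide adduct 3 (not isolated)
Conditions: THF, 0 °C → rt; then 1 M HCl (aq), 0 °C, 10 min
Reagents that add atoms: water, O
Why: Stork–Danheiser sequence: 1,2-addition of the Grignard reagent to the vinylogous ester carbonyl, then acid-promoted loss of the tertiary hydroxyl and hydrolysis of the enol ether transpose the enone. Brief cold dilute acid is enough for this collapse and should leave the dioxolane, which has no comparable cation stabilisation, intact.

Step 2
Reactants: 4 3-(1,3-dioxolan-2-ylmethyl)cyclopent-2-en-1-one; 5 trimethylaluminium; 6 allyl iodide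
Product: 9 (2R,3R)-3-(1,3-dioxolan-2-ylmethyl)-3-methyl-2-(prop-2-en-1-yl)cyclopentan-1-one, via dimethylaluminium enolate 7 (not isolated), via lithium trimethylaluminate enolate 8 (not isolated)
Conditions: Cu(OTf)2 (cat.), biphenol-based N,N-bis(1-arylethyl)phosphoramidite ligand (cat., antipode giving 3R), Et2O, −30 °C; then MeLi, THF, −30 °C; then 6, −30 → 0 °C
Reagents that add atoms: none
Why: AlMe3 reduces Cu(OTf)2 to a monovalent copper–phosphoramidite complex that takes up a methyl group and binds the enone as a π-complex while aluminium holds the carbonyl oxygen; oxidative addition gives a trivalent copper σ-alkyl at C3a, and reductive elimination forms C3a–CH3 and the aluminium enolate 7. MeLi converts 7 into the more nucleophilic aluminate 8, whose C8a attacks allyl iodide in an SN2 reaction and forms C8a–C8. The closest known reaction type is the copper-catalysed enantioselective conjugate addition of trialkylaluminium reagents to 3-substituted cyclic enones with trapping of the enolate by an allylic halide. No ring is closed in this step. C3a is controlled by the ligand, which directs methyl to the Si face of the β-carbon. C8a is controlled by the substrate: the iodide approaches the enolate face anti to the larger CH2–dioxolane arm and therefore syn to the methyl group, and since the same isomer should be favoured at equilibrium the epimerisable C8a–H does not work against the result. The step needs 1,4- over 1,2-addition (secured by copper), C- over O-allylation and mono- over bis-allylation (soft iodide, regiodefined enolate kept below 0 °C so that it does not equilibrate to the C2 side), and an intact dioxolane (ether solvent and low temperature temper the Lewis acidity of aluminium).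

Step 3
Reactants: 9 (2R,3R)-3-(1,3-dioxolan-2-ylmethyl)-3-methyl-2-(prop-2-en-1-yl)cyclopentan-1-one
Product: 10 2-{[(1R,2R)-3-ethylidene-1-methyl-2-(prop-2-en-1-yl)cyclopentyl]methyl}-1,3-dioxolane (E/Z mixture)
Conditions: EtPPh3Br, KN(SiMe3)2, THF, 0 °C; then 9, 0 °C → rt
Reagents that add atoms: ethyltriphenylphosphonium bromide, CC[P+](c1ccccc1)(c1ccccc1)c1ccccc1.[Br-]
Why: Wittig olefination of a cyclopentanone with a non-stabilised ylide; the ylide is preformed with a silylamide so that no alkoxide is present, and the ketone is added cold to keep enolisation toward C8a slower than addition. Both alkene isomers are usable because C1' becomes a ketone in step 8.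

Step 4
Reactants: 10 2-{[(1R,2R)-3-ethylidene-1-methyl-2-(prop-2-en-1-yl)cyclopentyl]methyl}-1,3-dioxolane
Product: 12 1-[(1S,2S,3R)-3-(1,3-dioxolan-2-ylmethyl)-2-(3-hydroxypropyl)-3-methylcyclopentyl]ethan-1-ol (both C1' epimers), via bis(9-BBN) trialkylborane adduct 11 (not isolated)
Conditions: 9-BBN (2.5 equiv), THF, rt → 65 °C; then NaOH (aq), H2O2, 0 °C → rt
Reagents that add atoms: hydrogen peroxide, OO
Why: Hydroboration–oxidation of both alkenes: boron goes to the allyl terminus (C6) and to C1' of the ethylidene, hydrogen to C1. With the C4 and C8 arms pseudo-equatorial and the C3a methyl pseudo-axial, the borane should add to the C1 face anti to that methyl and to the vicinal C8 arm, placing C1–H cis to C8a–H (C1 S). A borane with a single B–H is chosen so that the boron first bound at C6 cannot deliver hydride intramolecularly from the wrong face.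

Step 5
Reactants: 12 1-[(1S,2S,3R)-3-(1,3-dioxolan-2-ylmethyl)-2-(3-hydroxypropyl)-3-methylcyclopentyl]ethan-1-ol
Product: 13 3-[(1S,2S,5R)-5-(1,3-dioxolan-2-ylmethyl)-2-(1-hydroxyethyl)-5-methylcyclopentyl]propanal
Conditions: TEMPO (cat.), PhI(OAc)2, CH2Cl2, rt
Reagents that add atoms: none
Why: Oxoammonium (TEMPO) oxidation with PhI(OAc)2 as terminal oxidant is selective for primary over secondary alcohols, and anhydrous conditions stop at the aldehyde.

Step 6
Reactants: 13 3-[(1S,2S,5R)-5-(1,3-dioxolan-2-ylmethyl)-2-(1-hydroxyethyl)-5-methylcyclopentyl]propanal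
Product: 14 1-[(1S,2S,3R)-2-(but-3-yn-1-yl)-3-(1,3-dioxolan-2-ylmethyl)-3-methylcyclopentyl]ethan-1-ol
Conditions: dimethyl (1-diazo-2-oxopropyl)phosphonate, K2CO3, MeOH, 0 °C → rt
Reagents that add atoms: dimethyl (1-diazo-2-oxopropyl)phosphonate, CC(=O)C(=[N+]=[N-])P(=O)(OC)OC
Why: Ohira–Bestmann (Seyferth–Gilbert) homologation: methanolysis of the reagent gives the diazomethylphosphonate anion, which converts the aldehyde into the terminal alkyne through a diazoalkene and a 1,2-hydrogen shift. The carbonate base tolerates the free alcohol and the acetal, and the aldehyde has no α-stereocentre.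

Step 7
Reactants: 14 1-[(1S,2S,3R)-2-(but-3-yn-1-yl)-3-(1,3-dioxolan-2-ylmethyl)-3-methylcyclopentyl]ethan-1-ol
Product: 16 1-[(1S,2S,3R)-2-(3-bromobut-3-en-1-yl)-3-(1,3-dioxolan-2-ylmethyl)-3-methylcyclopentyl]ethan-1-ol, via internal alkenylalane 15 (not isolated)
Conditions: i-Bu2AlH (2.3 equiv), NiCl2(dppp) (cat.), THF, 0 °C → rt; then NBS, −20 → 0 °C
Reagents that add atoms: N-bromosuccinimide, O=C1CCC(=O)N1Br
Why: Nickel-catalysed α-selective (Markovnikov) hydroalumination of a terminal alkyne with the bidentate phosphine places aluminium on the internal carbon C6, and bromodealumination with NBS gives the 2-bromo-1-alkene. The first equivalent of hydride is consumed by the hydroxyl, and in THF the aluminium hydride should leave the dioxolane alone.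

Step 8
Reactants: 16 1-[(1S,2S,3R)-2-(3-bromobut-3-en-1-yl)-3-(1,3-dioxolan-2-ylmethyl)-3-methylcyclopentyl]ethan-1-ol
Product: 17 1-[(1S,2S,3R)-2-(3-bromobut-3-en-1-yl)-3-(1,3-dioxolan-2-ylmethyl)-3-methylcyclopentyl]ethan-1-one
Conditions: Dess–Martin periodinane, NaHCO3, CH2Cl2, 0 °C → rt
Reagents that add atoms: none
Why: Dess–Martin oxidation of the secondary alcohol under buffered, non-basic conditions, so that C1, now α to a ketone and in its less stable cis arrangement, is not epimerised. The two C1' epimers of 16 converge.

Step 9
Reactants: 18 5-bromo-2-methylpent-2-ene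
Product: 19 (S)-3-(2-bromoethyl)-2,2-dimethyloxirane
Conditions: L-fructose-derived Shi ketone (ent-Shi catalyst, cat.), KHSO5 (as Oxone), K2CO3, Bu4NHSO4, MeCN/CH2(OMe)2/aq. Na2B4O7 buffer, 0 °C
Reagents that add atoms: potassium peroxymonosulfate, [K+].[O-]S(=O)(=O)OO
Why: Shi asymmetric epoxidation: the chiral dioxirane formed from the ketone catalyst transfers oxygen to the trisubstituted alkene through a spiro transition state, which sets C4'. The pH is held near 10.5 to suppress Baeyer–Villiger loss of the catalyst, and the primary bromide is inert.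

Step 10
Reactants: 19 (S)-3-(2-bromoethyl)-2,2-dimethyloxirane
Product: 20 (S)-5-bromo-2-methylpent-1-en-3-ol
Conditions: lithium 2,2,6,6-tetramethylpiperidide (from the amine and n-BuLi), Et2AlCl, toluene, 0 °C; then 19, 0 °C → rt
Reagents that add atoms: none
Why: Aluminium amide-mediated isomerisation of a trisubstituted epoxide to an allylic alcohol: aluminium binds the epoxide oxygen and the hindered amide removes a proton from a methyl of the gem-dimethyl carbon in a syn elimination. Only the bond between oxygen and the gem-dimethyl carbon breaks, so the C4'–O stereocentre is retained and the isopropenyl group appears.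

Step 11
Reactants: 20 (S)-5-bromo-2-methylpent-1-en-3-ol
Product: 21 (S)-[(5-bromo-2-methylpent-1-en-3-yl)oxy]triethylsilane
Conditions: Et3SiCl, imidazole, CH2Cl2, 0 °C
Reagents that add atoms: chlorotriethylsilane, CC[Si](Cl)(CC)CC
Why: Silylation of a secondary alcohol with a silyl chloride and imidazole. The triethylsilyl ether survives Grignard formation and is removed later in the same acid step that opens the dioxolane.

Step 12
Reactants: 17 1-[(1S,2S,3R)-2-(3-bromobut-3-en-1-yl)-3-(1,3-dioxolan-2-ylmethyl)-3-methylcyclopentyl]ethan-1-one; 21 (S)-[(5-bromo-2-methylpent-1-en-3-yl)oxy]triethylsilane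
Product: 23 (2S,5S)-2-[(1S,2S,3R)-2-(3-bromobut-3-en-1-yl)-3-(1,3-dioxolan-2-ylmethyl)-3-methylcyclopentyl]-6-methyl-5-[(triethylsilyl)oxy]hept-6-en-2-ol, via Grignard reagent 22 (not isolated)
Conditions: 21, Mg, THF, rt → 40 °C; then CeCl3, THF, −78 °C; then 17, −78 → 0 °C; NH4Cl (aq)
Reagents that add atoms: none
Why: Organocerium addition: the Grignard reagent 22 is transmetalated to the weakly basic cerium reagent, which adds to the enolisable methyl ketone without deprotonating C1 or exchanging with the alkenyl bromide. Felkin–Anh control should set C1': with C8a (branched, bearing the cis C8 arm) as the large substituent anti to the nucleophile and C1–H on the side of the ketone methyl, the chain adds to the face that gives (S)-C1'. Adding the chain to a methyl ketone, rather than methyl to a chain ketone, is what makes this the required sense.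

Step 13
Reactants: 23 (2S,5S)-2-[(1S,2S,3R)-2-(3-bromobut-3-en-1-yl)-3-(1,3-dioxolan-2-ylmethyl)-3-methylcyclopentyl]-6-methyl-5-[(triethylsilyl)oxy]hept-6-en-2-ol
Product: 24 2-[(1R,2S,3S)-2-(3-bromobut-3-en-1-yl)-3-[(2S,5S)-2,5-dihydroxy-6-methylhept-6-en-2-yl]-1-methylcyclopentyl]acetaldehyde
Conditions: 1 M HCl (aq)/THF, 0 °C → rt
Reagents that add atoms: water, O
Why: Acid-catalysed acetal hydrolysis and protodesilylation in one operation: dilute aqueous acid opens the dioxolane to the C5 aldehyde and cleaves the triethylsilyl ether. The tertiary alcohol, the 2-bromoalkene and the isopropenyl carbinol need much stronger acid to ionise.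

Step 14
Reactants: 24 2-[(1R,2S,3S)-2-(3-bromobut-3-en-1-yl)-3-[(2S,5S)-2,5-dihydroxy-6-methylhept-6-en-2-yl]-1-methylcyclopentyl]acetaldehyde
Product: 25 (1S,3aR,5S,8aS)-1-[(2S,5S)-2,5-dihydroxy-6-methylhept-6-en-2-yl]-3a-methyl-6-methylidenedecahydroazulen-5-ol
Conditions: CrCl2 (excess), NiCl2 (cat.), DMF, rt, high dilution (0.005 M)
Reagents that add atoms: none
Why: Intramolecular Nozaki–Hiyama–Kishi reaction: zerovalent nickel (from NiCl2 and CrCl2) inserts into the C6–Br bond, and transmetalation gives an alkenyl species of trivalent chromium that adds only to the aldehyde, forming C5–C6 (7-exo-trig) and tolerating the free hydroxyls. In the chair-like transition state the chromium-bound aldehyde oxygen should take the pseudo-equatorial position, away from the axial C3a methyl, which gives the C5 alcohol trans to that methyl (C5 S).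

Step 15
Reactants: 25 (1S,3aR,5S,8aS)-1-[(2S,5S)-2,5-dihydroxy-6-methylhept-6-en-2-yl]-3a-methyl-6-methylidenedecahydroazulen-5-ol
Product: 26 (3S,6S)-6-[(1S,3aR,5S,8aS)-5-acetoxy-3a-methyl-6-methylidenedecahydroazulen-1-yl]-6-hydroxy-2-methylhept-1-en-3-yl acetate
Conditions: Ac2O, pyridine, DMAP (cat.), CH2Cl2, 0 °C → rt
Reagents that add atoms: acetic anhydride, CC(=O)OC(C)=O
Why: Nucleophile-catalysed acetylation: both secondary allylic alcohols are esterified, while the tertiary C1' hydroxyl is too hindered to react under these conditions. No stereocentre is touched.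

## Compound list

1 | 3-ethoxycyclopent-2-en-1-one | CCOC1=CC(=O)CC1 | starting material
2 | (1,3-dioxolan-2-ylmethyl)magnesium bromide | Br[Mg]CC1OCCO1 | starting material
3 | bromomagnesium 1-(1,3-dioxolan-2-ylmethyl)-3-ethoxycyclopent-2-en-1-olate (racemic) | CCOC1=CC(CC2OCCO2)(O[Mg]Br)CC1 | intermediate
4 | 3-(1,3-dioxolan-2-ylmethyl)cyclopent-2-en-1-one | O=C1CCC(CC2OCCO2)=C1 | intermediate
5 | trimethylaluminium | C[Al](C)C | starting material
6 | allyl iodide (3-iodoprop-1-ene) | C=CCI | starting material
7 | dimethylaluminium (R)-3-(1,3-dioxolan-2-ylmethyl)-3-methylcyclopent-1-en-1-olate | C[Al](C)OC1=C[C@@](C)(CC2OCCO2)CC1 | intermediate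
8 | lithium trimethyl[(R)-3-(1,3-dioxolan-2-ylmethyl)-3-methylcyclopent-1-en-1-olato]aluminate | [Li+].C[Al-](C)(C)OC1=C[C@@](C)(CC2OCCO2)CC1 | intermediate
9 | (2R,3R)-3-(1,3-dioxolan-2-ylmethyl)-3-methyl-2-(prop-2-en-1-yl)cyclopentan-1-one (allyl cis to methyl) | O=C1CC[C@](C)(CC2OCCO2)[C@H]1CC=C | intermediate
10 | 2-{[(1R,2R)-3-ethylidene-1-methyl-2-(prop-2-en-1-yl)cyclopentyl]methyl}-1,3-dioxolane (E/Z mixture) | CC=C1CC[C@](C)(CC2OCCO2)[C@H]1CC=C | intermediate
11 | bis(9-borabicyclo[3.3.1]nonan-9-yl) adduct of 10, boron on C6 and on C1' | CC(B1C2CCCC1CCC2)[C@H]1CC[C@](C)(CC2OCCO2)[C@H]1CCCB1C2CCCC1CCC2 | intermediate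
12 | 1-[(1S,2S,3R)-3-(1,3-dioxolan-2-ylmethyl)-2-(3-hydroxypropyl)-3-methylcyclopentyl]ethan-1-ol (both carbinol epimers) | CC(O)[C@H]1CC[C@](C)(CC2OCCO2)[C@H]1CCCO | intermediate
13 | 3-[(1S,2S,5R)-5-(1,3-dioxolan-2-ylmethyl)-2-(1-hydroxyethyl)-5-methylcyclopentyl]propanal | CC(O)[C@H]1CC[C@](C)(CC2OCCO2)[C@H]1CCC=O | intermediate
14 | 1-[(1S,2S,3R)-2-(but-3-yn-1-yl)-3-(1,3-dioxolan-2-ylmethyl)-3-methylcyclopentyl]ethan-1-ol | CC(O)[C@H]1CC[C@](C)(CC2OCCO2)[C@H]1CCC#C | intermediate
15 | diisobutylaluminium alkoxide of 14 carrying a diisobutylalumino group on the internal alkene carbon C6 | CC(O[Al](CC(C)C)CC(C)C)[C@H]1CC[C@](C)(CC2OCCO2)[C@H]1CCC(=C)[Al](CC(C)C)CC(C)C | intermediate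
16 | 1-[(1S,2S,3R)-2-(3-bromobut-3-en-1-yl)-3-(1,3-dioxolan-2-ylmethyl)-3-methylcyclopentyl]ethan-1-ol | CC(O)[C@H]1CC[C@](C)(CC2OCCO2)[C@H]1CCC(Br)=C | intermediate
17 | 1-[(1S,2S,3R)-2-(3-bromobut-3-en-1-yl)-3-(1,3-dioxolan-2-ylmethyl)-3-methylcyclopentyl]ethan-1-one | CC(=O)[C@H]1CC[C@](C)(CC2OCCO2)[C@H]1CCC(Br)=C | intermediate
18 | 5-bromo-2-methylpent-2-ene | CC(C)=CCCBr | starting material
19 | (S)-3-(2-bromoethyl)-2,2-dimethyloxirane | CC1(C)O[C@H]1CCBr | intermediate
20 | (S)-5-bromo-2-methylpent-1-en-3-ol | C=C(C)[C@H](CCBr)O | intermediate
21 | (S)-[(5-bromo-2-methylpent-1-en-3-yl)oxy]triethylsilane | C=C(C)[C@H](CCBr)O[Si](CC)(CC)CC | intermediate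
22 | (S)-{4-methyl-3-[(triethylsilyl)oxy]pent-4-en-1-yl}magnesium bromide | C=C(C)[C@H](CC[Mg]Br)O[Si](CC)(CC)CC | intermediate
23 | (2S,5S)-2-[(1S,2S,3R)-2-(3-bromobut-3-en-1-yl)-3-(1,3-dioxolan-2-ylmethyl)-3-methylcyclopentyl]-6-methyl-5-[(triethylsilyl)oxy]hept-6-en-2-ol | C=C(C)[C@H](CC[C@](C)(O)[C@H]1CC[C@](C)(CC2OCCO2)[C@H]1CCC(Br)=C)O[Si](CC)(CC)CC | intermediate
24 | 2-[(1R,2S,3S)-2-(3-bromobut-3-en-1-yl)-3-[(2S,5S)-2,5-dihydroxy-6-methylhept-6-en-2-yl]-1-methylcyclopentyl]acetaldehyde | C=C(C)[C@H](CC[C@](C)(O)[C@H]1CC[C@](C)(CC=O)[C@H]1CCC(Br)=C)O | intermediate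
25 | (1S,3aR,5S,8aS)-1-[(2S,5S)-2,5-dihydroxy-6-methylhept-6-en-2-yl]-3a-methyl-6-methylidenedecahydroazulen-5-ol | C=C(C)[C@H](CC[C@](C)(O)[C@H]1CC[C@]2(C)C[C@H](O)C(=C)CC[C@@H]12)O | intermediate
26 | (3S,6S)-6-[(1S,3aR,5S,8aS)-5-acetoxy-3a-methyl-6-methylidenedecahydroazulen-1-yl]-6-hydroxy-2-methylhept-1-en-3-yl acetate | C=C(C)[C@H](CC[C@](C)(O)[C@H]1CC[C@]2(C)C[C@H](OC(C)=O)C(=C)CC[C@@H]12)OC(C)=O | target

## Step count and least certain steps

Total step count: 15. Longest linear sequence: 12 steps (steps 1 to 8 and 12 to 15) from 1; the side-chain branch (steps 9 to 11) joins at step 12.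

**Step 2 (key step).** The most likely failure is poor facial discrimination in the allylation, because the electrophile has to tell a methyl group from a CH2–acetal arm on the neighbouring quaternary carbon. Slow alkylation of the aluminium-bound enolate would add to this by allowing proton transfer (regiochemical scrambling, bis-allylation), and coordination of the dioxolane oxygens to aluminium or copper could erode the enantioselectivity. The fallback sets out from 4 and comes back at 9. The conjugate addition is run as before, but aluminate 8 is quenched with allyl chloroformate to give allyl (R)-3-(1,3-dioxolan-2-ylmethyl)-3-methylcyclopent-1-en-1-yl carbonate F1. Decarboxylative Tsuji allylation (Pd2(dba)3, chiral phosphinooxazoline ligand, THF) then releases the enolate regiospecifically, and the chiral π-allyl complex of divalent palladium, not the small steric difference at C3a, selects the C8a face.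

**Step 3.** The most likely failure is enolisation of the hindered, α-branched ketone by the basic ylide, which returns starting material and scrambles C8a. The fallback sets out from 9 and comes back at 10, as a two-stage Peterson olefination with a non-basic nucleophile. The cerium reagent from [1-(trimethylsilyl)ethyl]magnesium chloride and CeCl3 adds to the ketone to give the β-hydroxysilane (2R,3R)-3-(1,3-dioxolan-2-ylmethyl)-3-methyl-2-(prop-2-en-1-yl)-1-[1-(trimethylsilyl)ethyl]cyclopentan-1-ol F2, and KH in THF eliminates it to 10.

**Step 4.** The most likely failure is incomplete facial selectivity at C1, since on the monocyclic diene the borane can also approach from the face of the C8 arm when the ring leaves its preferred conformation. The fallback sets out from 9, comes back at 12, bypasses step 3 as well, and sets C1 by heterogeneous hydrogenation.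
- Kinetic deprotonation on the C2 side (KN(SiMe3)2, PhNTf2, THF, −78 °C) gives (4R,5R)-4-(1,3-dioxolan-2-ylmethyl)-4-methyl-5-(prop-2-en-1-yl)cyclopent-1-en-1-yl trifluoromethanesulfonate F3.
- Hydroboration of the allyl group (9-BBN; NaBO3·4H2O) gives (4R,5R)-4-(1,3-dioxolan-2-ylmethyl)-5-(3-hydroxypropyl)-4-methylcyclopent-1-en-1-yl trifluoromethanesulfonate F4.
- Carbonylative Stille coupling (Pd(PPh3)4, CO, Me4Sn, LiCl) gives 1-[(4R,5R)-4-(1,3-dioxolan-2-ylmethyl)-5-(3-hydroxypropyl)-4-methylcyclopent-1-en-1-yl]ethan-1-one F5.
- Hydrogenation over Pd/C adds hydrogen to C1=C2 from the face anti to the C8 arm and gives 1-[(1S,2S,3R)-3-(1,3-dioxolan-2-ylmethyl)-2-(3-hydroxypropyl)-3-methylcyclopentyl]ethan-1-one F6.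
- NaBH4 reduces F6 to diol 12.

**Step 12.** The most likely failure is insufficient facial discrimination at the acetyl carbonyl. On the monocyclic ketone the large (C8a) and medium (C2) substituents differ only in branching and the acetyl group rotates freely, and a mixture of C1' epimers at a tertiary carbinol cannot be corrected afterwards. The fallback sets out from 17 and comes back at 25. The chain is added after the ring is closed, when C1 belongs to the rigid trans-fused hydroazulene and the acetyl group is held syn to the angular methyl.
- Dilute aqueous acid gives 2-[(1R,2S,3S)-3-acetyl-2-(3-bromobut-3-en-1-yl)-1-methylcyclopentyl]acetaldehyde F7.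
- CrCl2 with catalytic NiCl2 (aldehyde-selective) closes the ring to 1-[(1S,3aR,5S,8aS)-5-hydroxy-3a-methyl-6-methylidenedecahydroazulen-1-yl]ethan-1-one F8.
- The cerium reagent from 22 (one further equivalent for the C5 alkoxide) gives (1S,3aR,5S,8aS)-1-[(2S,5S)-2-hydroxy-6-methyl-5-(triethylsilyloxy)hept-6-en-2-yl]-3a-methyl-6-methylidenedecahydroazulen-5-ol F9.
- Dilute acid removes the silyl group and gives 25.

**Step 14.** The most likely failures are slow closure of the seven-membered ring, which lets protodemetalation and intermolecular addition compete, and incomplete facial selectivity at C5 because the forming ring is flexible. The fallback addresses the stereochemical problem by setting C5 through SN2 inversion; it sets out from 24 and comes back at 26. If the closure gives the C5 epimer (1S,3aR,5R,8aS)-1-[(2S,5S)-2,5-dihydroxy-6-methylhept-6-en-2-yl]-3a-methyl-6-methylidenedecahydroazulen-5-ol F10, the unhindered C4' hydroxyl is acetylated selectively (Ac2O, pyridine, 0 °C, no DMAP; the axial C5–OH, 1,3-syn to the angular methyl, reacts more slowly). This gives (3S,6S)-6-hydroxy-6-[(1S,3aR,5R,8aS)-5-hydroxy-3a-methyl-6-methylidenedecahydroazulen-1-yl]-2-methylhept-1-en-3-yl acetate F11. A Mitsunobu reaction with acetic acid (PPh3, diisopropyl azodicarboxylate) then inverts C5 and gives 26 directly.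

## Further compounds

F1 | step 2 | allyl (R)-3-(1,3-dioxolan-2-ylmethyl)-3-methylcyclopent-1-en-1-yl carbonate | C=CCOC(=O)OC1=C[C@@](C)(CC2OCCO2)CC1
F2 | step 3 | (2R,3R)-3-(1,3-dioxolan-2-ylmethyl)-3-methyl-2-(prop-2-en-1-yl)-1-[1-(trimethylsilyl)ethyl]cyclopentan-1-ol (mixture at C1 and at the silyl-bearing carbon) | CC([Si](C)(C)C)C1(O)CC[C@](C)(CC2OCCO2)[C@H]1CC=C
F3 | step 4 | (4R,5R)-4-(1,3-dioxolan-2-ylmethyl)-4-methyl-5-(prop-2-en-1-yl)cyclopent-1-en-1-yl trifluoromethanesulfonate | O=S(=O)(OC1=CC[C@](C)(CC2OCCO2)[C@H]1CC=C)C(F)(F)F
F4 | step 4 | (4R,5R)-4-(1,3-dioxolan-2-ylmethyl)-5-(3-hydroxypropyl)-4-methylcyclopent-1-en-1-yl trifluoromethanesulfonate | O=S(=O)(OC1=CC[C@](C)(CC2OCCO2)[C@H]1CCCO)C(F)(F)F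
F5 | step 4 | 1-[(4R,5R)-4-(1,3-dioxolan-2-ylmethyl)-5-(3-hydroxypropyl)-4-methylcyclopent-1-en-1-yl]ethan-1-one | CC(=O)C1=CC[C@](C)(CC2OCCO2)[C@H]1CCCO
F6 | step 4 | 1-[(1S,2S,3R)-3-(1,3-dioxolan-2-ylmethyl)-2-(3-hydroxypropyl)-3-methylcyclopentyl]ethan-1-one | CC(=O)[C@H]1CC[C@](C)(CC2OCCO2)[C@H]1CCCO
F7 | step 12 | 2-[(1R,2S,3S)-3-acetyl-2-(3-bromobut-3-en-1-yl)-1-methylcyclopentyl]acetaldehyde | CC(=O)[C@H]1CC[C@](C)(CC=O)[C@H]1CCC(Br)=C
F8 | step 12 | 1-[(1S,3aR,5S,8aS)-5-hydroxy-3a-methyl-6-methylidenedecahydroazulen-1-yl]ethan-1-one | CC(=O)[C@H]1CC[C@]2(C)C[C@H](O)C(=C)CC[C@@H]12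
F9 | step 12 | (1S,3aR,5S,8aS)-1-[(2S,5S)-2-hydroxy-6-methyl-5-(triethylsilyloxy)hept-6-en-2-yl]-3a-methyl-6-methylidenedecahydroazulen-5-ol | C=C(C)[C@H](CC[C@](C)(O)[C@H]1CC[C@]2(C)C[C@H](O)C(=C)CC[C@@H]12)O[Si](CC)(CC)CC
F10 | step 14 | (1S,3aR,5R,8aS)-1-[(2S,5S)-2,5-dihydroxy-6-methylhept-6-en-2-yl]-3a-methyl-6-methylidenedecahydroazulen-5-ol | C=C(C)[C@H](CC[C@](C)(O)[C@H]1CC[C@]2(C)C[C@@H](O)C(=C)CC[C@@H]12)O
F11 | step 14 | (3S,6S)-6-hydroxy-6-[(1S,3aR,5R,8aS)-5-hydroxy-3a-methyl-6-methylidenedecahydroazulen-1-yl]-2-methylhept-1-en-3-yl acetate | C=C(C)[C@H](CC[C@](C)(O)[C@H]1CC[C@]2(C)C[C@@H](O)C(=C)CC[C@@H]12)OC(C)=O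
A1 | alternative 1 | (7E)-9-(tert-butyldimethylsilyloxy)-3-diazo-7-methyldeca-1,7,9-trien-4-one | C=CC(=[N+]=[N-])C(=O)CC/C(C)=C/C(=C)O[Si](C)(C)C(C)(C)C
A2 | alternative 1 | 1-ethenyl-5-methyl-6-[1-(tert-butyldimethylsilyloxy)ethenyl]bicyclo[3.1.0]hexan-2-one, the two alkenyl groups cis | C=C[C@@]12C(=O)CC[C@]1(C)[C@H]2C(=C)O[Si](C)(C)C(C)(C)C
A3 | alternative 1 | (3aR)-5-(tert-butyldimethylsilyloxy)-3a-methyl-3,3a,6,7-tetrahydroazulen-1(2H)-one | O=C1CC[C@]2(C)C=C(O[Si](C)(C)C(C)(C)C)CCC=C12
A4 | alternative 2 | (3S,6S)-6-[(1S,2S,3R)-2-(3-bromobut-3-en-1-yl)-3-methyl-3-(2-oxoethyl)cyclopentyl]-6-hydroxy-2-methylhept-1-en-3-yl acetate | C=C(C)[C@H](CC[C@](C)(O)[C@H]1CC[C@](C)(CC=O)[C@H]1CCC(Br)=C)OC(C)=O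
A5 | alternative 2 | (3S,6S)-6-hydroxy-6-[(1S,3aR,5S,8aS)-5-hydroxy-3a-methyl-6-methylidenedecahydroazulen-1-yl]-2-methylhept-1-en-3-yl acetate | C=C(C)[C@H](CC[C@](C)(O)[C@H]1CC[C@]2(C)C[C@H](O)C(=C)CC[C@@H]12)OC(C)=O
A6 | alternative 3 | trans-fused 1-diazo-6,6-(ethylenedioxy)-4a-methylperhydrobenzo[7]annulen-2-one (4aR,9aR) | [N-]=[N+]=C1C(=O)CC[C@]2(C)CC3(OCCO3)CCC[C@@H]12
A7 | alternative 3 | methyl (1S,3aR,8aS)-5,5-(ethylenedioxy)-3a-methyldecahydroazulene-1-carboxylate | COC(=O)[C@H]1CC[C@]2(C)CC3(OCCO3)CCC[C@@H]12
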